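## The problem

Target 29 is a sesquilignan made of two halves: a 2-aryl-3-hydroxymethyl-2,3-dihydrobenzofuran (benzo ring A, oxygen ring B with O1, C2, C3, C3a, C7a, and the 4-hydroxy-3-methoxyphenyl ring C on C2) and a 1,4-diaryl furo[3,4-c]furan (rings D and E, atoms C1′ to C6a′, with the syringyl ring F on C4′). The halves are joined by one C(sp2)–C(sp3) bond from C5 of ring A to C1′. There are six stereocentres in two remote sets: C1′, C3a′, C4′ and C6a′ on the cis-fused furofuran (both aryl groups exo), and C2 and C3 on ring B, which are cis. The flat ring A lies between the sets, so neither can control the other; each must be made as a single enantiomer and the halves then joined. Within the furofuran the ring fusion and the convex face can steer the aryl-bearing carbons. Within ring B the cis arrangement is the less stable one: C2 is benzylic, para to an oxygen of ring C and bonded to an aryloxy leaving group, so acid (cation) or a free ring C phenoxide (quinone methide) can drain it to trans. C3 also becomes epimerisable as soon as its substituent is a carbonyl group. The three benzylic C–O bonds will not tolerate strong acid or hydrogenolysis, and the two phenols and the electron-rich arenes are sensitive to oxidants. The enabling feature is that O1 sits on the aromatic carbon C7a, ortho to C3a, which carries C3. The O1–C7a bond can therefore be made by metal-catalysed coupling of a C2 hydroxyl with an ortho halogen without breaking any bond to C2 or C3, and an open-chain anti alcohol then maps onto the cis ring. A second useful feature is that C5–H is the only C–H bond of ring A without an ortho neighbour.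

## Retrosynthesis

**Protecting groups (29 from 28).** No skeletal bond is cut. The last operation must be mild because the free ring C phenol makes C2 vulnerable, so both phenols and the primary alcohol are masked as acetates in 28 and released together by transesterification. Acetates are preferred to silyl ethers on the phenols because an acetoxy group is a poor donor: it holds the C2–O1 and C4′–O5′ benzylic ethers against ionisation during the Lewis acid union, and it survives fluoride.

**Union (28 from 16 and 27).** The C5–C1′ bond is cut. The neighbouring cuts, the benzylic C–O bonds of the furofuran, would require acid cyclisation of a tetraol in the presence of the cis ring and would set two benzylic centres with little bias. Cutting C5–C1′ gives two halves of similar size, each carrying only its own stereocentres. C1′ becomes an acetal carbon in 27, hence an oxocarbenium ion, and ring A becomes a nucleophile whose site of attack is fixed by a trifluoroborate group at C5 in 16. The forward step must deliver the aryl group to the convex face and must not ionise C2 or C4′.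

**Boron handle (16 from 14, 14 from 12).** The C5–B bond is traced to C5–H. A halogen carried at C5 from the start would compete with the ortho bromide in the ring closure, so a late sterically controlled C–H borylation is preferred; in 14 it can only go to C5. Compound 14 comes from 12 by exchange of the silyl ether for an acetate and acetylation of the alcohol.

**Hydroxymethyl group (12 from 10).** The C3 hydroxymethyl group is traced to a vinyl group by oxidative cleavage and reduction. A vinyl group is inert to base and copper, and it keeps a carbonyl group away from C3 until after the ring is closed; the aldehyde 11 then exists only transiently at low temperature.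

**Key disconnection (10 from 9).** The O1–C7a aryl ether bond is cut. Cutting O1–C2 instead would mean substitution at the benzylic stereocentre, which drifts to the trans isomer; cuts at C2–C3 or C3–C3a lead to cycloadditions or insertions that also favour trans. The O1–C7a cut touches no stereocentre, so precursor 9 is an open-chain anti bromo alcohol whose two centres can be set by acyclic stereocontrol. The forward step must form an aryl C–O bond from a secondary benzylic alcohol under basic, non-ionising conditions.

**Acyclic stereocontrol (9 from 5 and 7; 5 from 4; 4 from 1 and 2; 7 from 6).** The bond between the carbinol carbon and the aryl-bearing carbon is cut. An allylboration through a closed chair transition state turns the (E) geometry of 5 into the anti relationship, and a chiral acid catalyst sets the absolute configuration of both centres at once. The boronate 5 comes from the branched carbonate 4 by allylic borylation with transposition; 4 comes from aldehyde 1 and Grignard reagent 2; aldehyde 7 is silylated vanillin 6.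

**Acetal (27 from 25, 25 from 23).** The acetal carbon C1′ is traced to a vinyl group: oxidative cleavage of 23 gives an aldehyde that the cis hydroxymethyl group captures as the lactol 24, which is converted into the methyl acetal 25. A silyl-to-acetate exchange then gives 27.

**Ring E (23 from 22, 22 from 21).** The benzylic C4′–O5′ bond is cut. Ionisation of the benzylic alcohol of triol 22 can be answered only by the hydroxyl on C6′, which closes a five-membered ring; the other primary hydroxyl could only form an oxetane. The aryl group should settle trans to its neighbour, so the carbinol configuration of 22 need not be controlled. Triol 22 comes from 21 by hydride reduction of the lactone and of the acetal carbon.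

**Bridgeheads (21 from 19, 2 and 18; 18 from 17).** The C6a′–C1′ and C3a′–C4′ bonds are cut. Conjugate addition of a vinyl group to the chiral butenolide 19, anti to its menthyloxy group, sets C6a′; aldol trapping of the enolate by aldehyde 18, anti to the vinyl group, sets C3a′. The trans lactone becomes the cis-substituted tetrahydrofuran once the ring is re-formed through the other oxygen. Aldehyde 18 is silylated syringaldehyde 17.

## Roads not taken

**Alternative 1:** The cut is at both bridgehead-to-benzylic bonds of the furofuran (C3a′–C4′ and C6a′–C1′). In the forward key step the lithiated dithiane A1 adds to the β-carbon of butenolide 19 anti to the menthyloxy group and the enolate is trapped by aldehyde A2, giving the trans lactone A3. Its merits are real: one flask sets both bridgeheads from a cheap auxiliary and brings in both aryl-bearing carbons. For the furofuran alone it is shorter and more convergent than the five steps to 27, and the present plan borrows its logic for steps 10 and 11. Its weak points for this target lie elsewhere. Ring A arrives as a simple O-allyl guaiacyl group, so rings B and C must be grown afterwards on a phenol oxygen and its ortho carbon of a late intermediate, and the obvious annulation, oxidative phenol coupling, gives the trans ring. The dithiane must also be removed from an electron-rich substrate, and two benzylic C–O bonds are closed under acid with little kinetic bias between exo and endo. Against its better step economy for rings D and E, the chosen plan makes the difficult cis ring early, on small molecules, by a closure that cannot scramble it, and joins the halves in one regiodefined step.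

**Alternative 2:** The cut is at both benzylic C–O bonds (C1′–O2′ and C4′–O5′). In the forward key step a high-potential quinone oxidises each 4-hydroxybenzyl group of diol A4 to a para-quinone methide, the distal hydroxyl adds, and medioresinol A5 results. This is the shortest conceivable furofuran synthesis, it needs no protecting groups, and in step count it beats the chosen plan for that half. It requires a free phenol para to each benzylic carbon, however. In the target the oxygen para to C1′ is O1, an ether of ring B, so the oxidation can only be run before ring B exists, and it again ends at A5 with the cis ring still to be annulated. With ring B in place the oxidant would dehydrogenate C2–C3 to the benzofuran. Both new benzylic centres are also set by reversible quinone methide addition, where exo and endo isomers lie close in energy. The chosen plan sets kinetic control of each benzylic centre and full compatibility with the cis ring against this brevity.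

**Alternative 3:** The cut is at O2′–C1′ and C1′–C6a′. In the forward key step a silyl triflate exchanges the hydroxymethyl group of dihydrofuran A6 into the aryl acetal A7, the enol ether carbon attacks the oxocarbenium ion (a Prins-type closure of the second ring) and methanol caps C6′, giving the methyl acetal A8 with exo aryl groups. The union and the ring formation coincide, the exo selectivity is good, and since the aryl partner is an aldehyde acetal the method could in principle accept a preformed cis ring, which would make it as convergent as step 14. Its liabilities are the extra methoxy group on C6′, which must be removed by ionic hydrogenation and so exposes every benzylic ether to Lewis acid a second time, and the enantiopure trans dihydrofuran A6, which is a multi-step target in itself. As formulated it also delivers an O-allyl guaiacyl ring A and leaves the cis ring for later. The chosen plan has no reduction after the union, and it draws its aryl nucleophile from a C–H bond of the finished cis ring, so no formyl group has to be carried through the copper step.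

Key step: step 5

Remarks on the chemistry:
- The sense of induction in step 4 is taken from the parent allylboration of aromatic aldehydes, where the (R)-acid leads to Re-face attack; the (S)-acid is therefore specified for the (1S) carbinol. If the γ-aryl reagent responds in the opposite sense, the antipodal acid is used.
- Compounds 21 and 22 are carried as mixtures of carbinol epimers and 24 to 27 as mixtures of anomers. These centres are re-set in steps 11 and 14, so their SMILES are written without configuration at those carbons.
- Butenolide 19 is taken to be purchased as the single (5R) diastereomer.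

Step 1
Reactants: 1 2-bromo-3-methoxybenzaldehyde; 2 vinylmagnesium bromide
Product: 4 rac-1-(2-bromo-3-methoxyphenyl)prop-2-en-1-yl methyl carbonate, via bromomagnesium allylic alkoxide 3 (not isolated)
Conditions: 2 (1.2 equiv), THF, −78 → 0 °C; then ClCO2Me (1.5 equiv), 0 °C → rt
Reagents that add atoms: methyl chloroformate, COC(=O)Cl
Why: Grignard 1,2-addition to a non-enolisable aryl aldehyde, followed by O-acylation of the magnesium alkoxide in the same flask; the aryl bromide is inert to the Grignard reagent at low temperature, and the carbinol centre may be racemic because step 2 erases it.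

Step 2
Reactants: 4 rac-1-(2-bromo-3-methoxyphenyl)prop-2-en-1-yl methyl carbonate
Product: 5 (E)-2-[3-(2-bromo-3-methoxyphenyl)prop-2-en-1-yl]-4,4,5,5-tetramethyl-1,3,2-dioxaborolane
Conditions: CuCl (5 mol%), Xantphos (5 mol%), KOt-Bu (10 mol%), B2pin2 (1.1 equiv), THF, 0 °C → rt
Reagents that add atoms: bis(pinacolato)diboron, CC1(C)OB(OC1(C)C)B1OC(C)(C)C(C)(C)O1
Why: Copper-catalysed γ-selective (SN2′) allylic borylation: the complex (Xantphos)Cu–Bpin adds across the terminal alkene with boron on the terminal carbon, and β-elimination of the carbonate gives the conjugated (E)-alkene. The leaving group releases CO2 and methoxide, which regenerates the copper boryl complex, and the hindered aryl bromide is not touched at this temperature.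

Step 3
Reactants: 6 vanillin
Product: 7 3-methoxy-4-(triisopropylsilyloxy)benzaldehyde
Conditions: TIPSCl, imidazole, DMF, rt
Reagents that add atoms: chlorotriisopropylsilane, CC(C)[Si](Cl)(C(C)C)C(C)C
Why: Imidazole-promoted silylation of a phenol; the bulky triisopropylsilyl ether is chosen because it has to survive hot carbonate in step 5, and because a free phenol would compete as a nucleophile in that step.

Step 4
Reactants: 5 (E)-2-[3-(2-bromo-3-methoxyphenyl)prop-2-en-1-yl]-4,4,5,5-tetramethyl-1,3,2-dioxaborolane; 7 3-methoxy-4-(triisopropylsilyloxy)benzaldehyde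
Product: 9 (1S,2R)-2-(2-bromo-3-methoxyphenyl)-1-[3-methoxy-4-(triisopropylsilyloxy)phenyl]but-3-en-1-ol, via borate ester 8 (not isolated)
Conditions: (S)-TRIP [(S)-3,3′-bis(2,4,6-triisopropylphenyl)-1,1′-binaphthyl-2,2′-diyl hydrogen phosphate] (5 mol%), 4 Å MS, toluene, −30 °C → rt; aqueous work-up
Reagents that add atoms: none
Why: Chiral phosphoric acid-catalysed allylboration through a closed chair (Zimmerman–Traxler-type) transition state in which the aryl group of 7 and the γ-aryl group of (E)-5 are both equatorial, so the anti diastereomer follows from the alkene geometry. The (S)-acid, hydrogen-bonded to a boronate oxygen and the formyl hydrogen, should direct attack to the Si face, setting (1S) and with it (2R); the borate ester 8 is cleaved on work-up.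

Step 5
Reactants: 9 (1S,2R)-2-(2-bromo-3-methoxyphenyl)-1-[3-methoxy-4-(triisopropylsilyloxy)phenyl]but-3-en-1-ol
Product: 10 (2S,3R)-3-ethenyl-7-methoxy-2-[3-methoxy-4-(triisopropylsilyloxy)phenyl]-2,3-dihydro-1-benzofuran
Conditions: CuI (10 mol%), 3,4,7,8-tetramethyl-1,10-phenanthroline (20 mol%), Cs2CO3 (2 equiv), toluene, 110 °C
Reagents that add atoms: none
Why: Intramolecular Ullmann-type C–O coupling: Cs2CO3 deprotonates the secondary benzylic alcohol, the alkoxide passes to the phenanthroline-bound monovalent copper centre, the ortho C–Br bond adds oxidatively, and C–O reductive elimination from the six-membered trivalent copper aryl alkoxide releases 10 and the catalyst. The closest known reaction type is the copper-catalysed cyclisation of 2-(2-haloaryl)ethanols to 2,3-dihydrobenzofurans. The one ring is closed by forming O1–C7a, a five-membered closure onto an sp2 carbon that lies inside the new ring, brought about by reductive elimination and not by direct substitution. No stereocentre is created: C2 and C3 come from step 4, and because neither the C2–O bond nor any bond to C3 is broken, the anti relationship of 9 must appear as the cis relationship of 10. The step needs chemoselectivity for coupling over β-hydride loss from the copper alkoxide and over hydrodebromination, and it needs the aryl silyl ether to survive; the chelating electron-rich ligand, the favourable five-ring geometry and a non-polar solvent in which the carbonate is barely soluble should secure this. The methoxy group next to bromine slows oxidative addition, which is why a temperature near 110 °C is planned. The basic, non-ionising medium leaves benzylic C2 configurationally safe, and the C3–H bond is far too weakly acidic for carbonate.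

Step 6
Reactants: 10 (2S,3R)-3-ethenyl-7-methoxy-2-[3-methoxy-4-(triisopropylsilyloxy)phenyl]-2,3-dihydro-1-benzofuran
Product: 12 [(2S,3S)-7-methoxy-2-[3-methoxy-4-(triisopropylsilyloxy)phenyl]-2,3-dihydro-1-benzofuran-3-yl]methanol, via aldehyde 11 (not isolated)
Conditions: O3, CH2Cl2/MeOH (4:1), Sudan Red 7B, −78 °C; then NaBH4, −78 → 0 °C
Reagents that add atoms: ozone, [O-][O+]=O
Why: Ozonolysis of a terminal alkene with reductive borohydride work-up; hydride is added at −78 °C so that aldehyde 11, whose C3–H is benzylic and α to the carbonyl and whose ring oxygen is β to it, is reduced before it can epimerise or open. The terminal alkene reacts faster than the arenes, and the dye marks the endpoint; the descriptor at C3 changes from R to S only because the substituent priorities change.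

Step 7
Reactants: 12 [(2S,3S)-7-methoxy-2-[3-methoxy-4-(triisopropylsilyloxy)phenyl]-2,3-dihydro-1-benzofuran-3-yl]methanol
Product: 14 [(2S,3S)-2-(4-acetoxy-3-methoxyphenyl)-7-methoxy-2,3-dihydro-1-benzofuran-3-yl]methyl acetate, via diol 13 (not isolated)
Conditions: TBAF, AcOH, THF, 0 °C; then Ac2O, Et3N, DMAP, 0 °C → rt
Reagents that add atoms: acetic anhydride, CC(=O)OC(C)=O
Why: Fluoride desilylation of the aryl silyl ether followed by DMAP-catalysed acetylation of the phenol and the primary alcohol in the same flask; the acetic acid buffer keeps the liberated phenol protonated, so no quinone methide pathway opens at C2. The acetates survive fluoride and Lewis acid in steps 8 and 14 and make ring C a poor donor.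

Step 8
Reactants: 14 [(2S,3S)-2-(4-acetoxy-3-methoxyphenyl)-7-methoxy-2,3-dihydro-1-benzofuran-3-yl]methyl acetate
Product: 16 potassium [(2S,3S)-3-(acetoxymethyl)-2-(4-acetoxy-3-methoxyphenyl)-7-methoxy-2,3-dihydro-1-benzofuran-5-yl]trifluoroborate, via pinacol boronate 15 (not isolated)
Conditions: [Ir(cod)OMe]2 (1.5 mol%), 4,4′-di-tert-butyl-2,2′-bipyridine (3 mol%), B2pin2 (0.7 equiv), THF, 80 °C; then aq. KHF2, MeOH, rt
Reagents that add atoms: bis(pinacolato)diboron, CC1(C)OB(OC1(C)C)B1OC(C)(C)C(C)(C)O1; potassium hydrogen difluoride, [K+].F[H-]F
Why: Sterically controlled iridium-catalysed aromatic C–H borylation (a trivalent iridium tris(boryl) bipyridine complex) should attack the only C–H bond without an ortho substituent, C5 of ring A, since every C–H bond of ring C is flanked. KHF2 then converts boronate 15 into the trifluoroborate in the same flask; esters and aryl ethers are tolerated by both stages.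

Step 9
Reactants: 17 syringaldehyde
Product: 18 4-(tert-butyldimethylsilyloxy)-3,5-dimethoxybenzaldehyde
Conditions: TBSCl, imidazole, DMF, rt
Reagents that add atoms: tert-butyl(chloro)dimethylsilane, CC(C)(C)[Si](C)(C)Cl
Why: Imidazole-promoted silylation of a phenol; the silyl ether, flanked by two methoxy groups, should withstand the enolate, hydride and acid of steps 10 and 11.

Step 10
Reactants: 19 (5R)-5-(l-menthyloxy)furan-2(5H)-one; 2 vinylmagnesium bromide; 18 4-(tert-butyldimethylsilyloxy)-3,5-dimethoxybenzaldehyde
Product: 21 (3S,4R,5R)-3-{[4-(tert-butyldimethylsilyloxy)-3,5-dimethoxyphenyl](hydroxy)methyl}-4-ethenyl-5-(l-menthyloxy)dihydrofuran-2(3H)-one (carbinol epimers), via magnesium enolate 20 (not isolated)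
Conditions: 2 (2.2 equiv), CuBr·SMe2 (1.1 equiv), THF, −78 °C; 19, −78 °C; then 18, −78 → −40 °C; aq. NH4Cl
Reagents that add atoms: none
Why: Tandem cuprate conjugate addition–aldol reaction: (CH2=CH)2CuMgBr adds to the β-carbon of the butenolide anti to the menthyloxy group, which sets C6a′, and the magnesium enolate 20 is trapped by aldehyde 18 anti to the new vinyl group, which sets C3a′. The carbinol centre forms as a mixture, which does not matter because step 11 re-sets it.

Step 11
Reactants: 21 (3S,4R,5R)-3-{[4-(tert-butyldimethylsilyloxy)-3,5-dimethoxyphenyl](hydroxy)methyl}-4-ethenyl-5-(l-menthyloxy)dihydrofuran-2(3H)-one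
Product: 23 [(2S,3R,4R)-2-[4-(tert-butyldimethylsilyloxy)-3,5-dimethoxyphenyl]-4-ethenyltetrahydrofuran-3-yl]methanol, via triol 22 (not isolated)
Conditions: LiAlH4, THF, 0 °C; aq. potassium sodium tartrate work-up; then TsOH·H2O (10 mol%), CH2Cl2, 0 °C → rt
Reagents that add atoms: none
Why: Hydride reduction of the lactone and, after ring opening to the aldehyde, of the menthyl acetal carbon gives triol 22 and menthol. Acid then ionises the electron-rich benzylic alcohol, and the only hydroxyl that can reach it through a five-membered ring closes the tetrahydrofuran (SN1 cycloetherification). The aryl group should settle trans to the neighbouring hydroxymethyl group in the product-like transition state, which fixes C4′, while the trans lactone substituents end up cis on the new ring.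

Step 12
Reactants: 23 [(2S,3R,4R)-2-[4-(tert-butyldimethylsilyloxy)-3,5-dimethoxyphenyl]-4-ethenyltetrahydrofuran-3-yl]methanol
Product: 25 (3aR,4S,6aR)-4-[4-(tert-butyldimethylsilyloxy)-3,5-dimethoxyphenyl]-1-methoxytetrahydro-1H,3H-furo[3,4-c]furan (anomers), via lactol 24 (not isolated)
Conditions: O3, CH2Cl2/MeOH (4:1), Sudan Red 7B, −78 °C; Me2S, −78 °C → rt; then PPTS (10 mol%), MeOH, rt
Reagents that add atoms: ozone, [O-][O+]=O; methanol, CO
Why: Ozonolysis with reductive dimethyl sulfide work-up gives the aldehyde, which the cis hydroxymethyl group captures at once as the cis-fused lactol 24. Mild acid-catalysed acetal exchange in methanol (Fischer-type glycosidation) gives the methyl acetal; both anomers lead to the same oxocarbenium ion in step 14.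

Step 13
Reactants: 25 (3aR,4S,6aR)-4-[4-(tert-butyldimethylsilyloxy)-3,5-dimethoxyphenyl]-1-methoxytetrahydro-1H,3H-furo[3,4-c]furan
Product: 27 4-[(3aR,4S,6aR)-1-methoxytetrahydro-1H,3H-furo[3,4-c]furan-4-yl]-2,6-dimethoxyphenyl acetate (anomers), via phenol 26 (not isolated)
Conditions: TBAF, THF, 0 °C; then Ac2O, Et3N, DMAP, 0 °C → rt
Reagents that add atoms: acetic anhydride, CC(=O)OC(C)=O
Why: Fluoride cleavage of the aryl silyl ether and acetylation of the phenoxide in the same flask; the acetal is inert to both. The aryl acetate deactivates ring F and the C4′ benzylic ether towards the Lewis acid of step 14 and matches the protecting groups of 16.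

Step 14
Reactants: 16 potassium [(2S,3S)-3-(acetoxymethyl)-2-(4-acetoxy-3-methoxyphenyl)-7-methoxy-2,3-dihydro-1-benzofuran-5-yl]trifluoroborate; 27 4-[(3aR,4S,6aR)-1-methoxytetrahydro-1H,3H-furo[3,4-c]furan-4-yl]-2,6-dimethoxyphenyl acetate
Product: 28 [(2S,3S)-2-(4-acetoxy-3-methoxyphenyl)-5-[(1S,3aR,4S,6aR)-4-(4-acetoxy-3,5-dimethoxyphenyl)tetrahydro-1H,3H-furo[3,4-c]furan-1-yl]-7-methoxy-2,3-dihydro-1-benzofuran-3-yl]methyl acetate
Conditions: 16 (1.3 equiv), BF3·OEt2 (2.5 equiv), CH2Cl2/MeCN, −40 → 0 °C
Reagents that add atoms: none
Why: Lewis acid-promoted coupling of a potassium aryltrifluoroborate with an acetal: BF3 abstracts fluoride from 16, the resulting aryldifluoroborane ionises the methoxy acetal of 27 to the bicyclic oxocarbenium ion and delivers the aryl group from boron at the ipso carbon C5. Attack should occur on the convex face of the cis-fused bicycle, anti to ring E, so C1′ is formed exo; the acetoxy groups para to C2 and C4′ hold those benzylic ethers against ionisation at low temperature.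

Step 15
Reactants: 28 [(2S,3S)-2-(4-acetoxy-3-methoxyphenyl)-5-[(1S,3aR,4S,6aR)-4-(4-acetoxy-3,5-dimethoxyphenyl)tetrahydro-1H,3H-furo[3,4-c]furan-1-yl]-7-methoxy-2,3-dihydro-1-benzofuran-3-yl]methyl acetate
Product: 29 4-[(2S,3S)-5-[(1S,3aR,4S,6aR)-4-(4-hydroxy-3,5-dimethoxyphenyl)tetrahydro-1H,3H-furo[3,4-c]furan-1-yl]-3-(hydroxymethyl)-7-methoxy-2,3-dihydro-1-benzofuran-2-yl]-2-methoxyphenol (CNP0126146.1)
Conditions: K2CO3 (0.5 equiv), MeOH, 0 °C → rt; pH 7 phosphate buffer
Reagents that add atoms: none
Why: Base-catalysed transesterification (methanolysis) of two aryl acetates and one primary acetate; no stereocentre carries an acidic hydrogen. The reaction is run cold and stopped with buffer so that the ring C phenoxide has little time to open the cis ring through a quinone methide.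

## Compound list

1 | 2-bromo-3-methoxybenzaldehyde | COc1cccc(C=O)c1Br | starting material
2 | vinylmagnesium bromide | C=C[Mg]Br | starting material
3 | bromomagnesium 1-(2-bromo-3-methoxyphenyl)prop-2-en-1-olate (racemic, not isolated) | COc1cccc(C(C=C)O[Mg]Br)c1Br | intermediate
4 | rac-1-(2-bromo-3-methoxyphenyl)prop-2-en-1-yl methyl carbonate | COC(=O)OC(C=C)c1cccc(OC)c1Br | intermediate
5 | (E)-2-[3-(2-bromo-3-methoxyphenyl)prop-2-en-1-yl]-4,4,5,5-tetramethyl-1,3,2-dioxaborolane | COc1cccc(/C=C/CB2OC(C)(C)C(C)(C)O2)c1Br | intermediate
6 | vanillin | COc1cc(C=O)ccc1O | starting material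
7 | 3-methoxy-4-(triisopropylsilyloxy)benzaldehyde | COc1cc(C=O)ccc1O[Si](C(C)C)(C(C)C)C(C)C | intermediate
8 | pinacol borate ester of alcohol 9 (not isolated) | COc1cc([C@@H](OB2OC(C)(C)C(C)(C)O2)[C@H](C=C)c2cccc(OC)c2Br)ccc1O[Si](C(C)C)(C(C)C)C(C)C | intermediate
9 | (1S,2R)-2-(2-bromo-3-methoxyphenyl)-1-[3-methoxy-4-(triisopropylsilyloxy)phenyl]but-3-en-1-ol (anti) | COc1cc([C@@H](O)[C@H](C=C)c2cccc(OC)c2Br)ccc1O[Si](C(C)C)(C(C)C)C(C)C | intermediate
10 | (2S,3R)-3-ethenyl-7-methoxy-2-[3-methoxy-4-(triisopropylsilyloxy)phenyl]-2,3-dihydro-1-benzofuran (cis) | COc1cc([C@H]2Oc3c(OC)cccc3[C@H]2C=C)ccc1O[Si](C(C)C)(C(C)C)C(C)C | intermediate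
11 | (2S,3R)-7-methoxy-2-[3-methoxy-4-(triisopropylsilyloxy)phenyl]-2,3-dihydro-1-benzofuran-3-carbaldehyde (cis, not isolated) | COc1cc([C@H]2Oc3c(OC)cccc3[C@H]2C=O)ccc1O[Si](C(C)C)(C(C)C)C(C)C | intermediate
12 | [(2S,3S)-7-methoxy-2-[3-methoxy-4-(triisopropylsilyloxy)phenyl]-2,3-dihydro-1-benzofuran-3-yl]methanol (cis) | COc1cc([C@H]2Oc3c(OC)cccc3[C@H]2CO)ccc1O[Si](C(C)C)(C(C)C)C(C)C | intermediate
13 | 4-[(2S,3S)-3-(hydroxymethyl)-7-methoxy-2,3-dihydro-1-benzofuran-2-yl]-2-methoxyphenol (not isolated) | COc1cc([C@H]2Oc3c(OC)cccc3[C@H]2CO)ccc1O | intermediate
14 | [(2S,3S)-2-(4-acetoxy-3-methoxyphenyl)-7-methoxy-2,3-dihydro-1-benzofuran-3-yl]methyl acetate | COc1cc([C@H]2Oc3c(OC)cccc3[C@H]2COC(C)=O)ccc1OC(C)=O | intermediate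
15 | [(2S,3S)-2-(4-acetoxy-3-methoxyphenyl)-7-methoxy-5-(4,4,5,5-tetramethyl-1,3,2-dioxaborolan-2-yl)-2,3-dihydro-1-benzofuran-3-yl]methyl acetate (not isolated) | COc1cc([C@H]2Oc3c(OC)cc(B4OC(C)(C)C(C)(C)O4)cc3[C@H]2COC(C)=O)ccc1OC(C)=O | intermediate
16 | potassium [(2S,3S)-3-(acetoxymethyl)-2-(4-acetoxy-3-methoxyphenyl)-7-methoxy-2,3-dihydro-1-benzofuran-5-yl]trifluoroborate | COc1cc([C@H]2Oc3c(OC)cc([B-](F)(F)F)cc3[C@H]2COC(C)=O)ccc1OC(C)=O.[K+] | intermediate
17 | syringaldehyde | COc1cc(C=O)cc(OC)c1O | starting material
18 | 4-(tert-butyldimethylsilyloxy)-3,5-dimethoxybenzaldehyde | COc1cc(C=O)cc(OC)c1O[Si](C)(C)C(C)(C)C | intermediate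
19 | (5R)-5-{[(1R,2S,5R)-5-methyl-2-(propan-2-yl)cyclohexyl]oxy}furan-2(5H)-one | O=C1O[C@@H](O[C@@H]2C[C@H](C)CC[C@H]2C(C)C)C=C1 | starting material
20 | bromomagnesium enolate of trans-4-ethenyl-5-(l-menthyloxy)dihydrofuran-2(3H)-one (not isolated) | C=C[C@@H]1C=C(O[Mg]Br)O[C@H]1O[C@@H]2C[C@H](C)CC[C@H]2C(C)C | intermediate
21 | (3S,4R,5R)-3-{[4-(tert-butyldimethylsilyloxy)-3,5-dimethoxyphenyl](hydroxy)methyl}-4-ethenyl-5-(l-menthyloxy)dihydrofuran-2(3H)-one (carbinol epimers) | O=C1O[C@@H](O[C@@H]2C[C@H](C)CC[C@H]2C(C)C)[C@H](C=C)[C@H]1C(O)c1cc(OC)c(O[Si](C)(C)C(C)(C)C)c(OC)c1 | intermediate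
22 | (2R,3R)-2-{[4-(tert-butyldimethylsilyloxy)-3,5-dimethoxyphenyl](hydroxy)methyl}-3-ethenylbutane-1,4-diol (carbinol epimers, not isolated) | C=C[C@@H](CO)[C@H](CO)C(O)c1cc(OC)c(O[Si](C)(C)C(C)(C)C)c(OC)c1 | intermediate
23 | [(2S,3R,4R)-2-[4-(tert-butyldimethylsilyloxy)-3,5-dimethoxyphenyl]-4-ethenyltetrahydrofuran-3-yl]methanol (aryl trans to hydroxymethyl, hydroxymethyl cis to vinyl) | C=C[C@H]1CO[C@H](c2cc(OC)c(O[Si](C)(C)C(C)(C)C)c(OC)c2)[C@H]1CO | intermediate
24 | (3aR,4S,6aR)-4-[4-(tert-butyldimethylsilyloxy)-3,5-dimethoxyphenyl]tetrahydro-1H,3H-furo[3,4-c]furan-1-ol (anomers, not isolated) | OC1OC[C@H]2[C@@H]1CO[C@@H]2c1cc(OC)c(O[Si](C)(C)C(C)(C)C)c(OC)c1 | intermediate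
25 | (3aR,4S,6aR)-4-[4-(tert-butyldimethylsilyloxy)-3,5-dimethoxyphenyl]-1-methoxytetrahydro-1H,3H-furo[3,4-c]furan (anomers) | COC1OC[C@H]2[C@@H]1CO[C@@H]2c1cc(OC)c(O[Si](C)(C)C(C)(C)C)c(OC)c1 | intermediate
26 | 4-[(3aR,4S,6aR)-1-methoxytetrahydro-1H,3H-furo[3,4-c]furan-4-yl]-2,6-dimethoxyphenol (anomers, not isolated) | COC1OC[C@H]2[C@@H]1CO[C@@H]2c1cc(OC)c(O)c(OC)c1 | intermediate
27 | 4-[(3aR,4S,6aR)-1-methoxytetrahydro-1H,3H-furo[3,4-c]furan-4-yl]-2,6-dimethoxyphenyl acetate (anomers) | COC1OC[C@H]2[C@@H]1CO[C@@H]2c1cc(OC)c(OC(C)=O)c(OC)c1 | intermediate
28 | [(2S,3S)-2-(4-acetoxy-3-methoxyphenyl)-5-[(1S,3aR,4S,6aR)-4-(4-acetoxy-3,5-dimethoxyphenyl)tetrahydro-1H,3H-furo[3,4-c]furan-1-yl]-7-methoxy-2,3-dihydro-1-benzofuran-3-yl]methyl acetate | COc1cc([C@H]2Oc3c(OC)cc([C@H]4OC[C@H]5[C@@H]4CO[C@@H]5c4cc(OC)c(OC(C)=O)c(OC)c4)cc3[C@H]2COC(C)=O)ccc1OC(C)=O | intermediate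
29 | 4-[(2S,3S)-5-[(1S,3aR,4S,6aR)-4-(4-hydroxy-3,5-dimethoxyphenyl)tetrahydro-1H,3H-furo[3,4-c]furan-1-yl]-3-(hydroxymethyl)-7-methoxy-2,3-dihydro-1-benzofuran-2-yl]-2-methoxyphenol | COc1cc([C@H]2Oc3c(OC)cc([C@H]4OC[C@H]5[C@@H]4CO[C@@H]5c4cc(OC)c(O)c(OC)c4)cc3[C@H]2CO)ccc1O | target

## Step count and risks

Total step count: 15. Longest linear sequence: 9 steps (steps 1, 2, 4, 5, 6, 7, 8, 14 and 15, from compound 1). The furofuran branch contributes steps 9 to 13, and step 3 supplies aldehyde 7.

**Step 5 (key step).** The most likely failure is slow oxidative addition at the C–Br bond, which is flanked by the methoxy group and the branched benzylic carbon. At the temperature then required, the copper alkoxide may lose a β-hydride (oxidation to the ketone with hydrodebromination), or the carbonate may strip the aryl silyl ether and release a phenoxide that couples intermolecularly. The fallback changes the metal and with it the elementary steps. It sets out from 9 and returns at 10 by palladium-catalysed intramolecular C–O coupling (Pd2(dba)3, a bulky di-tert-butyl(biaryl)phosphine, Cs2CO3, toluene, 70–80 °C). Hindered aryl bromides add readily to zerovalent palladium, and the bulky ligand drives C–O reductive elimination from the divalent palladium alkoxide ahead of β-hydride loss. The same bond is formed and the carbinol C–O bond is again untouched. This fallback makes no new compound (F0).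

**Step 4.** The conjugated γ-aryl allylboronate is a weaker nucleophile than the parent allyl reagent, so catalyst turnover may be slow, and the enantioselectivity may be eroded or even reversed relative to the model behind the choice of the (S)-acid. The diastereoselectivity is not in doubt, since it comes from the chair transition state. The fallback sets out from 5 and 7 and abandons asymmetric catalysis: the thermal, or Sc(OTf)3-catalysed, allylboration gives the anti alcohol as a racemate, that is 9 together with its mirror image, (1R,2S)-2-(2-bromo-3-methoxyphenyl)-1-[3-methoxy-4-(triisopropylsilyloxy)phenyl]but-3-en-1-ol F1. The enantiomers are separated by preparative chromatography on a chiral stationary phase, F1 is discarded, and the route is rejoined at 9.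

**Step 6.** The configuration at C3 may be lost, or ring B may open by β-elimination of the ring A phenoxide, at the stage of aldehyde 11 if reduction lags behind cleavage; ozone may also attack the electron-rich arenes before the alkene is consumed. The fallback sets out from 10 and replaces ozone by a two-stage cleavage of Lemieux–Johnson type. Catalytic K2OsO4·2H2O with N-methylmorpholine N-oxide gives 1-[(2S,3S)-7-methoxy-2-[3-methoxy-4-(triisopropylsilyloxy)phenyl]-2,3-dihydro-1-benzofuran-3-yl]ethane-1,2-diol F2 as a mixture of carbinol epimers. F2 is cleaved with NaIO4 in buffered THF/water at 0 °C with NaBH4 added to the same flask, so the aldehyde is reduced as it forms under near-neutral conditions; the route is rejoined at 12.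

**Step 14.** Adventitious HF may protodeboronate the electron-rich trifluoroborate 16 before the aryl group is transferred. Separately, the Lewis acid may reversibly ionise the new C1′–O2′ bond, which is activated by the para oxygen O1; this would erode the exo configuration, since exo and endo aryl isomers of furofurans lie close in energy, and prolonged exposure could also ionise C2. The fallback sets out from 14 and 27 and returns at 28 without boron: a direct Friedel–Crafts arylation of the oxocarbenium ion by arene 14 with catalytic TMSOTf at −78 °C. It relies on the innate preference for C5, which is para to O1 and unhindered, while ring C is deactivated by its acetate and C4 is shielded by the C3 substituent. Arene 14 is also what protodeboronation of 16 returns. This fallback makes no new compound (F0).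

**Step 15.** Once the ring C acetate is cleaved, the phenoxide may expel the ring A aryloxide to give a para-quinone methide whose reclosure favours the trans ring, so C2 may epimerise while the slower primary acetate is still being removed. The fallback sets out from 28 and returns at 29 by reductive instead of basic deacylation: excess i-Bu2AlH in CH2Cl2 at −78 °C, followed by a neutral aqueous potassium sodium tartrate work-up. The phenol is then held as a covalent aluminium aryloxide at low temperature and no free phenoxide is present. This fallback makes no new compound (F0).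

## Further compounds

F1 | step 4 | (1R,2S)-2-(2-bromo-3-methoxyphenyl)-1-[3-methoxy-4-(triisopropylsilyloxy)phenyl]but-3-en-1-ol (enantiomer of 9) | COc1cc([C@H](O)[C@@H](C=C)c2cccc(OC)c2Br)ccc1O[Si](C(C)C)(C(C)C)C(C)C
F0 | step 5 | none | none
F2 | step 6 | 1-[(2S,3S)-7-methoxy-2-[3-methoxy-4-(triisopropylsilyloxy)phenyl]-2,3-dihydro-1-benzofuran-3-yl]ethane-1,2-diol (carbinol epimers) | COc1cc([C@H]2Oc3c(OC)cccc3[C@H]2C(O)CO)ccc1O[Si](C(C)C)(C(C)C)C(C)C
F0 | step 14 | none | none
F0 | step 15 | none | none
A1 | alternative 1 | 2-[4-(tert-butyldimethylsilyloxy)-3,5-dimethoxyphenyl]-1,3-dithiane | COc1cc(C2SCCCS2)cc(OC)c1O[Si](C)(C)C(C)(C)C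
A2 | alternative 1 | 4-(allyloxy)-3-methoxybenzaldehyde | C=CCOc1ccc(C=O)cc1OC
A3 | alternative 1 | trans-3-[(4-allyloxy-3-methoxyphenyl)(hydroxy)methyl]-4-{2-[4-(tert-butyldimethylsilyloxy)-3,5-dimethoxyphenyl]-1,3-dithian-2-yl}-5-(l-menthyloxy)dihydrofuran-2-one | C=CCOc1ccc(cc1OC)[C@@H](O)[C@H]1C(=O)O[C@@H](O[C@@H]2C[C@H](C)CC[C@H]2C(C)C)[C@@H]1C1(SCCCS1)c1cc(OC)c(O[Si](C)(C)C(C)(C)C)c(OC)c1
A4 | alternative 2 | (2R,3R)-2-(4-hydroxy-3-methoxybenzyl)-3-(4-hydroxy-3,5-dimethoxybenzyl)butane-1,4-diol | COc1cc(C[C@@H](CO)[C@H](CO)Cc2cc(OC)c(O)c(OC)c2)ccc1O
A5 | alternative 2 | medioresinol, (1S,3aR,4S,6aR) enantiomer | COc1cc(ccc1O)[C@H]1OC[C@H]2[C@@H]1CO[C@@H]2c1cc(OC)c(O)c(OC)c1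
A6 | alternative 3 | [(2S,3R)-2-[4-(tert-butyldimethylsilyloxy)-3,5-dimethoxyphenyl]-2,3-dihydrofuran-3-yl]methanol | OC[C@H]1C=CO[C@@H]1c1cc(OC)c(O[Si](C)(C)C(C)(C)C)c(OC)c1
A7 | alternative 3 | 1-(allyloxy)-4-(dimethoxymethyl)-2-methoxybenzene | C=CCOc1ccc(C(OC)OC)cc1OC
A8 | alternative 3 | furofuran methyl acetal with exo aryl groups and a methoxy group on C6′ | C=CCOc1ccc(cc1OC)[C@H]1OC[C@H]2[C@@H]1[C@H](OC)O[C@@H]2c1cc(OC)c(O[Si](C)(C)C(C)(C)C)c(OC)c1
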